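**Strategy.** The route disconnects the bond between C5, the cyclobutane methine on the one-carbon bridge, and quaternary C6 of the seven-membered ring C (numbering below). C5 is carried as the carbonyl carbon of a bicyclo[3.1.1]heptan-6-one (rings A and B) made by intramolecular vinylketene–alkene [2+2] cycloaddition. The key step exploits two features: C9 on C10 points across ring A toward C5 (1,3-cis), and C14 and O9 are cis on ring C, so they are tied as a δ-lactone bearing a tertiary selenide at C6. Radical cyclization onto the derived N-aziridinylimine closes ring C, forms C5–C6 with loss of nitrogen, leaves C5 as CH, and sets C5 and C6 through the tether.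

Key step: step 14

Numbering in the text (longipinane skeleton): C1 ketone carbon; C2 CH2; C3 CH(CH3); C4 and C11 the cyclobutane CH atoms shared with ring B (C4 next to C3, C11 next to C1); C5 the cyclobutane CH between C4 and C11; C6 the carbon with CH3 and C14H2OH; C7 and C9 the CH–O carbons; C8 CH2; C10 the quaternary cyclobutane carbon with CH3. Ring A = C4–C5–C11–C10; ring B = C1–C2–C3–C4–C5–C11; ring C = C5–C6–C7–C8–C9–C10 closed through C4 or C11. Systematic names carry their own locants.

Remarks on the chemistry: (i) the sense of induction in step 7 is assumed to be (R)-BINOL → 9R; the other BINOL antipode is used if it proves opposite. (ii) C6 is carried as a mixture of both epimers from step 8 to step 13; the centre becomes a radical in step 14. (iii) trans-1-Amino-2,3-diphenylaziridine is used as the racemate. (iv) Step 18 installs two angeloyl groups and therefore consumes two equivalents of angelic acid, both activated as the same mixed anhydride.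

**Step 1**
Reactants: 1 (S)-4-benzyl-3-propanoyl-1,3-oxazolidin-2-one; 2 ethyl (E)-4-bromo-3-methylbut-2-enoate
Product: 3 (S)-4-benzyl-3-[(2R,4E)-6-ethoxy-2,4-dimethyl-6-oxohex-4-enoyl]-1,3-oxazolidin-2-one
Conditions: NaN(SiMe3)2, THF, −78 °C; then 2, −78 → −40 °C
Reagents that add atoms: none
Why: Evans asymmetric alkylation: the chelated Z-enolate is alkylated by the allylic bromide on the face away from the benzyl group, which sets C3 as R.

**Step 2**
Reactants: 3 (S)-4-benzyl-3-[(2R,4E)-6-ethoxy-2,4-dimethyl-6-oxohex-4-enoyl]-1,3-oxazolidin-2-one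
Product: 4 ethyl (2E,5R)-6-hydroxy-3,5-dimethylhex-2-enoate
Conditions: LiBH4, MeOH (1 equiv), Et2O, 0 °C
Reagents that add atoms: none
Why: Reductive removal of the auxiliary: LiBH4 should cleave the activated imide much faster than it touches the β,β-disubstituted conjugated ester, and C3 is not affected.

**Step 3**
Reactants: 4 ethyl (2E,5R)-6-hydroxy-3,5-dimethylhex-2-enoate
Product: 5 ethyl (2E,5R)-3,5-dimethyl-6-oxohex-2-enoate
Conditions: Dess–Martin periodinane, NaHCO3, CH2Cl2, 0 °C → rt; used at once
Reagents that add atoms: none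
Why: Dess–Martin oxidation gives the α-branched aldehyde under buffered conditions that should not epimerize C3.

**Step 4**
Reactants: 5 ethyl (2E,5R)-3,5-dimethyl-6-oxohex-2-enoate; 6 2-(triphenyl-λ5-phosphanylidene)propanal
Product: 7 ethyl (2E,5R,6E)-3,5,7-trimethyl-8-oxoocta-2,6-dienoate
Conditions: toluene, 80 °C
Reagents that add atoms: none
Why: Wittig reaction with the formyl-stabilized ylide is E-selective, placing C3 and C9 trans on the new C4=C10 alkene; this geometry is later translated into the C10 configuration.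

**Step 5**
Reactants: 8 ethyl 2-methyl-3-oxobutanoate
Product: 9 ethyl 2-methyl-3-(trimethylsilyloxy)but-2-enoate
Conditions: Me3SiCl, Et3N, hexane, rt
Reagents that add atoms: chlorotrimethylsilane, C[Si](C)(C)Cl
Why: Soft enolization of the β-keto ester and O-silylation give the silyl enol ether.

**Step 6**
Reactants: 9 ethyl 2-methyl-3-(trimethylsilyloxy)but-2-enoate
Product: 10 1-ethoxy-2-methyl-1,3-bis(trimethylsilyloxy)buta-1,3-diene
Conditions: LiN(iPr)2, THF, −78 °C; then Me3SiCl
Reagents that add atoms: chlorotrimethylsilane, C[Si](C)(C)Cl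
Why: γ-Deprotonation and O-silylation of the ester enolate give the 1,3-bis(silyloxy)diene, the dianion equivalent of the keto ester.

**Step 7**
Reactants: 7 ethyl (2E,5R,6E)-3,5,7-trimethyl-8-oxoocta-2,6-dienoate; 10 1-ethoxy-2-methyl-1,3-bis(trimethylsilyloxy)buta-1,3-diene
Product: 12 diethyl (2E,5R,6E,8R)-8-hydroxy-3,5,7,11-tetramethyl-10-oxododeca-2,6-dienedioate, via bis-silyl aldol adduct 11 (not isolated)
Conditions: Ti(OiPr)4 (10 mol %), (R)-BINOL (10 mol %), 4 Å molecular sieves, THF, −78 °C → rt; then 1 M HCl, THF, 0 °C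
Reagents that add atoms: none
Why: Vinylogous Mukaiyama aldol reaction: the terminal diene carbon adds to the aldehyde (the conjugated ester is inert), the chiral Ti(OiPr)4/BINOL Lewis acid selects the aldehyde face that gives 9R, and acid then removes both silyl groups.

**Step 8**
Reactants: 12 diethyl (2E,5R,6E,8R)-8-hydroxy-3,5,7,11-tetramethyl-10-oxododeca-2,6-dienedioate
Product: 13 diethyl (2E,5R,6E,8R)-8-hydroxy-3,5,7,11-tetramethyl-10-oxo-11-(phenylselanyl)dodeca-2,6-dienedioate
Conditions: PhSeCl (1.05 equiv), pyridine, CH2Cl2, 0 °C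
Reagents that add atoms: benzeneselenenyl chloride, Cl[Se]c1ccccc1
Why: Electrophilic selenenylation of the β-keto ester enol at carbon should be faster than attack on either alkene; it makes C6 non-enolizable and installs the radical precursor.

**Step 9**
Reactants: 13 diethyl (2E,5R,6E,8R)-8-hydroxy-3,5,7,11-tetramethyl-10-oxo-11-(phenylselanyl)dodeca-2,6-dienedioate
Product: 14 diethyl (2E,5R,6E,8R,10R)-8,10-dihydroxy-3,5,7,11-tetramethyl-11-(phenylselanyl)dodeca-2,6-dienedioate
Conditions: Me4NBH(OAc)3, MeCN/AcOH, −30 °C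
Reagents that add atoms: none
Why: Evans–Saksena reduction: the C9 hydroxyl binds the borohydride and delivers hydride intramolecularly, which should give the 1,3-anti diol and thus 7R.

**Step 10**
Reactants: 14 diethyl (2E,5R,6E,8R,10R)-8,10-dihydroxy-3,5,7,11-tetramethyl-11-(phenylselanyl)dodeca-2,6-dienedioate
Product: 16 (2E,5R,6E)-7-[(2R,4R)-4-hydroxy-5-methyl-6-oxo-5-(phenylselanyl)oxan-2-yl]-3,5-dimethylocta-2,6-dienoic acid, via dihydroxy diacid 15 (not isolated)
Conditions: LiOH, THF/MeOH/H2O, 40 °C; then 1 M HCl to pH 2; toluene, 50 °C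
Reagents that add atoms: water (delivered as LiOH), O
Why: Saponification of both esters followed by acidification: the δ-hydroxy acid should close to the six-membered lactone O9–C14 (the only lactone that can form), leaving the enoic acid free, and the anti diol gives the lactone with the C7 hydroxyl cis to the alkenyl group.

**Step 11**
Reactants: 16 (2E,5R,6E)-7-[(2R,4R)-4-hydroxy-5-methyl-6-oxo-5-(phenylselanyl)oxan-2-yl]-3,5-dimethylocta-2,6-dienoic acid
Product: 17 (2E,5R,6E)-7-[(2R,4R)-4-acetoxy-5-methyl-6-oxo-5-(phenylselanyl)oxan-2-yl]-3,5-dimethylocta-2,6-dienoic acid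
Conditions: Ac2O, pyridine, DMAP (cat.), CH2Cl2, rt; aqueous NaHCO3, then pH 3
Reagents that add atoms: acetic anhydride, CC(=O)OC(C)=O
Why: Acetylation protects O7 (β-elimination is impossible because C6 bears no hydrogen), and the mixed anhydride formed at the acid is hydrolysed in the work-up.

**Step 12**
Reactants: 17 (2E,5R,6E)-7-[(2R,4R)-4-acetoxy-5-methyl-6-oxo-5-(phenylselanyl)oxan-2-yl]-3,5-dimethylocta-2,6-dienoic acid
Product: 20 7-(lactonyl)-4,7-dimethyl-2-methylidenebicyclo[3.1.1]heptan-6-one (longipinane C1 bears the methylidene group; C5 is the ketone), via acid chloride 18 (not isolated), via vinylketene 19 (not isolated)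
Conditions: (COCl)2, DMF (cat.), benzene, rt, evaporate; then slow addition to Et3N, toluene, 110 °C, 0.005 M
Reagents that add atoms: none
Why: Intramolecular vinylketene–alkene [2+2] cycloaddition: vinylogous dehydrochlorination at the C1 methyl group gives the vinylketene, whose carbonyl carbon (C5) bonds to C4 and whose α-carbon (C11) bonds to C10, forming ring A inside ring B; the E alkene places the C10 methyl syn and the lactone anti to the C1–C3 bridge, and 1,3-allylic strain between the C3 substituents and the C10 methyl directs the ketene to the face that leaves the C3 methyl on the side of the C5 bridge.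

**Step 13**
Reactants: 20 7-(lactonyl)-4,7-dimethyl-2-methylidenebicyclo[3.1.1]heptan-6-one
Product: 21 N-(trans-2,3-diphenylaziridin-1-yl)imine of ketone 20
Conditions: trans-1-amino-2,3-diphenylaziridine, AcOH (cat.), CH2Cl2, 0 °C → rt
Reagents that add atoms: trans-1-amino-2,3-diphenylaziridine, NN1C(c2ccccc2)C1c1ccccc1
Why: Condensation of the strained cyclobutanone, the only ketone present, with the N-aminoaziridine gives the N-aziridinylimine radical acceptor.

**Step 14**
Reactants: 21 N-(trans-2,3-diphenylaziridin-1-yl)imine of ketone 20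
Product: 22 7-O-acetyl-1-methylidene-longipinan-14,9-olide (lactone-bridged tetracycle)
Conditions: Bu3SnH (1.3 equiv, syringe pump), AIBN, benzene, 80 °C, 0.003 M
Reagents that add atoms: none
Why: Bu3Sn• abstracts the phenylselanyl group to give the planar lactone-stabilized tertiary radical at C6, which adds to C5 of the cyclobutanone-derived C=N; the aminyl radical then opens the aziridine, extrudes trans-stilbene and N2, and the resulting C5 radical takes hydrogen from Bu3SnH. The closest known reaction type is the tin hydride radical cyclization onto N-aziridinylimines, in which a ketone carbon receives one new C–C and one new C–H bond. Ring C is closed in the 7-exo-trig mode, and because C6 sits in the δ-lactone the closure gives a lactone-bridged bicyclo[3.2.2] array spanning the one-carbon bridge. C6 is set by the tether (C14 stays bound to O9 on the face of ring C turned to C11, so the methyl group must take the face turned to C4), and C5 is set because the lactone hangs from C10 anti to the C1–C3 bridge and can reach C5 only from that face, so that hydrogen arrives syn to the bridge. The step needs ring closure to outrun direct reduction of the C6 radical, and fragmentation of the aminyl radical to outrun β-scission of the cyclobutane; slow addition of Bu3SnH at high dilution, the 1,3-cis preorganization across ring A and the fast aziridine opening should secure both.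

**Step 15**
Reactants: 22 7-O-acetyl-1-methylidene-longipinan-14,9-olide
Product: 23 1-methylidene-longipinane-7,9,14-triol
Conditions: LiAlH4, THF, 0 → 50 °C
Reagents that add atoms: none
Why: LiAlH4 opens the lactone reductively to the C14 primary and C9 secondary alcohols and cleaves the acetate, with no stereocentre touched.

**Step 16**
Reactants: 23 1-methylidene-longipinane-7,9,14-triol
Product: 24 14-O-(tert-butyldimethylsilyl)-1-methylidene-longipinane-7,9-diol
Conditions: tBuMe2SiCl (1.05 equiv), imidazole, DMF, 0 °C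
Reagents that add atoms: tert-butyldimethylsilyl chloride, CC(C)(C)[Si](C)(C)Cl
Why: The primary C14 hydroxyl should be silylated much faster than the two secondary hydroxyls, each flanked by a quaternary carbon.

**Step 17**
Reactants: 24 14-O-(tert-butyldimethylsilyl)-1-methylidene-longipinane-7,9-diol
Product: 25 14-(tert-butyldimethylsilyloxy)-7,9-dihydroxylongipinan-1-one
Conditions: O3, CH2Cl2/MeOH, −78 °C; then Me2S
Reagents that add atoms: ozone, [O-][O+]=O
Why: Ozonolysis of the only alkene, the exocyclic methylidene group, unmasks the C1 ketone before any angelate is present.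

**Step 18**
Reactants: 25 14-(tert-butyldimethylsilyloxy)-7,9-dihydroxylongipinan-1-one; 26 angelic acid ((Z)-2-methylbut-2-enoic acid), first equivalent
Product: 28 7,9-bis-O-angeloyl-14-(tert-butyldimethylsilyloxy)longipinan-1-one, via mixed anhydride 27 (not isolated)
Conditions: 26 (3 equiv in all), 2,4,6-trichlorobenzoyl chloride (3 equiv), Et3N, toluene, rt; then 25, 80 °C (no DMAP)
Reagents that add atoms: angelic acid (second equivalent of 26), C/C=C(/C)C(=O)O
Why: Yamaguchi esterification with the preformed mixed anhydride, run without a nucleophilic catalyst: two equivalents of the anhydride acylate the two secondary alcohols, one angeloyl group each, with retention of the Z geometry of the angeloyl group.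

**Step 19**
Reactants: 28 7,9-bis-O-angeloyl-14-(tert-butyldimethylsilyloxy)longipinan-1-one
Product: 29 target, 7,9-bis-O-angeloyl-14-hydroxylongipinan-1-one
Conditions: HF·pyridine, pyridine, THF, 0 °C → rt
Reagents that add atoms: none
Why: Buffered fluoride cleaves the silyl ether and should leave the angelates, the ketone and the cyclobutane untouched.

**Compound list**

1 | (S)-4-benzyl-3-propanoyl-1,3-oxazolidin-2-one | CCC(=O)N1[C@@H](Cc2ccccc2)COC1=O | starting material
2 | ethyl (E)-4-bromo-3-methylbut-2-enoate | CCOC(=O)/C=C(C)/CBr | starting material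
3 | (S)-4-benzyl-3-[(2R,4E)-6-ethoxy-2,4-dimethyl-6-oxohex-4-enoyl]-1,3-oxazolidin-2-one | CCOC(=O)/C=C(C)/C[C@@H](C)C(=O)N1[C@@H](Cc2ccccc2)COC1=O | intermediate
4 | ethyl (2E,5R)-6-hydroxy-3,5-dimethylhex-2-enoate | CCOC(=O)/C=C(C)/C[C@@H](C)CO | intermediate
5 | ethyl (2E,5R)-3,5-dimethyl-6-oxohex-2-enoate | CCOC(=O)/C=C(C)/C[C@@H](C)C=O | intermediate
6 | 2-(triphenyl-λ5-phosphanylidene)propanal | CC(C=O)=P(c1ccccc1)(c1ccccc1)c1ccccc1 | starting material
7 | ethyl (2E,5R,6E)-3,5,7-trimethyl-8-oxoocta-2,6-dienoate | CCOC(=O)/C=C(C)/C[C@@H](C)/C=C(C)/C=O | intermediate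
8 | ethyl 2-methyl-3-oxobutanoate | CCOC(=O)C(C)C(C)=O | starting material
9 | ethyl 2-methyl-3-(trimethylsilyloxy)but-2-enoate | CCOC(=O)C(C)=C(C)O[Si](C)(C)C | intermediate
10 | 1-ethoxy-2-methyl-1,3-bis(trimethylsilyloxy)buta-1,3-diene | CCOC(O[Si](C)(C)C)=C(C)C(=C)O[Si](C)(C)C | intermediate
11 | diethyl (2E,5R,6E,8R)-3,5,7,11-tetramethyl-8,10-bis(trimethylsilyloxy)dodeca-2,6,10-trienedioate (bis-silyl aldol adduct) | CCOC(=O)/C=C(C)/C[C@@H](C)/C=C(C)/[C@H](O[Si](C)(C)C)CC(O[Si](C)(C)C)=C(C)C(=O)OCC | intermediate (not isolated)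
12 | diethyl (2E,5R,6E,8R)-8-hydroxy-3,5,7,11-tetramethyl-10-oxododeca-2,6-dienedioate (both C11 epimers) | CCOC(=O)/C=C(C)/C[C@@H](C)/C=C(C)/[C@H](O)CC(=O)C(C)C(=O)OCC | intermediate
13 | diethyl (2E,5R,6E,8R)-8-hydroxy-3,5,7,11-tetramethyl-10-oxo-11-(phenylselanyl)dodeca-2,6-dienedioate (both C11 epimers) | CCOC(=O)/C=C(C)/C[C@@H](C)/C=C(C)/[C@H](O)CC(=O)C(C)([Se]c1ccccc1)C(=O)OCC | intermediate
14 | diethyl (2E,5R,6E,8R,10R)-8,10-dihydroxy-3,5,7,11-tetramethyl-11-(phenylselanyl)dodeca-2,6-dienedioate (anti diol; both C11 epimers) | CCOC(=O)/C=C(C)/C[C@@H](C)/C=C(C)/[C@H](O)C[C@@H](O)C(C)([Se]c1ccccc1)C(=O)OCC | intermediate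
15 | (2E,5R,6E,8R,10R)-8,10-dihydroxy-3,5,7,11-tetramethyl-11-(phenylselanyl)dodeca-2,6-dienedioic acid | OC(=O)/C=C(C)/C[C@@H](C)/C=C(C)/[C@H](O)C[C@@H](O)C(C)([Se]c1ccccc1)C(=O)O | intermediate (not isolated)
16 | (2E,5R,6E)-7-[(2R,4R)-4-hydroxy-5-methyl-6-oxo-5-(phenylselanyl)oxan-2-yl]-3,5-dimethylocta-2,6-dienoic acid (cis-2,4-disubstituted lactone) | O[C@@H]1C[C@@H](OC(=O)C1(C)[Se]c1ccccc1)/C(C)=C/[C@H](C)C/C(C)=C/C(=O)O | intermediate
17 | (2E,5R,6E)-7-[(2R,4R)-4-acetoxy-5-methyl-6-oxo-5-(phenylselanyl)oxan-2-yl]-3,5-dimethylocta-2,6-dienoic acid | CC(=O)O[C@@H]1C[C@@H](OC(=O)C1(C)[Se]c1ccccc1)/C(C)=C/[C@H](C)C/C(C)=C/C(=O)O | intermediate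
18 | acid chloride of 17 | CC(=O)O[C@@H]1C[C@@H](OC(=O)C1(C)[Se]c1ccccc1)/C(C)=C/[C@H](C)C/C(C)=C/C(Cl)=O | intermediate (not isolated)
19 | vinylketene from 18 (3-methylidene-1-oxo-1,6-diene) | CC(=O)O[C@@H]1C[C@@H](OC(=O)C1(C)[Se]c1ccccc1)/C(C)=C/[C@H](C)CC(=C)C=C=O | intermediate (not isolated)
20 | 7-[(2R,4R)-4-acetoxy-5-methyl-6-oxo-5-(phenylselanyl)oxan-2-yl]-4,7-dimethyl-2-methylidenebicyclo[3.1.1]heptan-6-one; 7-methyl syn and lactone anti to the C2–C4 bridge, 4-methyl (R) on the side of the ketone bridge | CC(=O)O[C@@H]1C[C@@H](OC(=O)C1(C)[Se]c1ccccc1)[C@]2(C)[C@@H]3C(=O)[C@H]2C(=C)C[C@H]3C | intermediate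
21 | N-(trans-2,3-diphenylaziridin-1-yl)imine of 20 (racemic aziridine, two diastereomers) | CC(=O)O[C@@H]1C[C@@H](OC(=O)C1(C)[Se]c1ccccc1)[C@]2(C)[C@@H]3C(=NN4C(c5ccccc5)C4c4ccccc4)[C@H]2C(=C)C[C@H]3C | intermediate
22 | 7-O-acetyl-1-methylidene-longipinan-14,9-olide (C14 carbonyl lactonized to O9; all skeleton stereocentres as in the target) | CC(=O)O[C@@H]1C[C@@H](O4)[C@]2(C)[C@@H]3[C@@H]([C@H]2C(=C)C[C@H]3C)[C@@]1(C)C4=O | intermediate
23 | 1-methylidene-longipinane-7,9,14-triol | O[C@@H]1C[C@@H](O)[C@]2(C)[C@@H]3[C@@H]([C@H]2C(=C)C[C@H]3C)[C@@]1(C)CO | intermediate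
24 | 14-O-(tert-butyldimethylsilyl)-1-methylidene-longipinane-7,9-diol | O[C@@H]1C[C@@H](O)[C@]2(C)[C@@H]3[C@@H]([C@H]2C(=C)C[C@H]3C)[C@@]1(C)CO[Si](C)(C)C(C)(C)C | intermediate
25 | 14-(tert-butyldimethylsilyloxy)-7,9-dihydroxylongipinan-1-one | O[C@@H]1C[C@@H](O)[C@]2(C)[C@@H]3[C@@H]([C@H]2C(=O)C[C@H]3C)[C@@]1(C)CO[Si](C)(C)C(C)(C)C | intermediate
26 | angelic acid, (Z)-2-methylbut-2-enoic acid | C/C=C(/C)C(=O)O | starting material
27 | angelic 2,4,6-trichlorobenzoic anhydride | C/C=C(/C)C(=O)OC(=O)c1c(Cl)cc(Cl)cc1Cl | intermediate (not isolated)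
28 | 7,9-bis-O-angeloyl-14-(tert-butyldimethylsilyloxy)longipinan-1-one | C/C=C(/C)C(=O)O[C@@H]1C[C@@H](OC(=O)/C(C)=C\C)[C@]2(C)[C@@H]3[C@@H]([C@H]2C(=O)C[C@H]3C)[C@@]1(C)CO[Si](C)(C)C(C)(C)C | intermediate
29 | 7,9-bis-O-angeloyl-14-hydroxylongipinan-1-one | C/C=C(/C)C(=O)O[C@@H]1C[C@@H](OC(=O)/C(C)=C\C)[C@]2(C)[C@@H]3[C@@H]([C@H]2C(=O)C[C@H]3C)[C@@]1(C)CO | target

**Step count.** Total: 19 steps. Longest linear sequence: 17 steps (steps 1–4 and 7–19); steps 5 and 6 form the diene branch.

**Steps most likely to fail**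

1. Step 14 (key step). The tertiary C6 radical may be reduced by Bu3SnH before the bridged seven-membered transition state is reached, returning the selenium-free lactone. Fallback: set out from 21 and run the closure as a phenylselanyl group-transfer chain with no hydride present (Bu3SnSnBu3 cat., AIBN, benzene, 80 °C). The C5 radical formed after loss of stilbene and N2 should then take the PhSe group from a second molecule of 21, giving the C5 phenylselenide of the bridged lactone F1. A separate reduction of F1 (Bu3SnH, AIBN, benzene, 80 °C) returns to the route at 22.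

2. Step 12. The alkene is deactivated by the allylic acyloxy group at C9, so the vinylketene may be lost to oligomerization or to deprotonation at C2 instead of the C1 methyl group. Fallback: set out from 17, convert acid chloride 18 with pyrrolidine into the pyrrolidine amide F2, and activate it with Tf2O and 2,4,6-collidine in 1,2-dichloroethane at reflux. The more electrophilic vinylketeniminium ion should undergo the same intramolecular [2+2] cycloaddition to the cyclobutaniminium triflate F3. Aqueous NaHCO3 hydrolysis of F3 returns to the route at 20.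

3. Step 18. Both hydroxyl groups are secondary and flanked by quaternary carbons, so acylation may stall after the first ester, and forcing may isomerize the angeloyl group from Z to E. Fallback: set out from 25 and esterify both alcohols with 2-[bis(2,2,2-trifluoroethoxy)phosphoryl]propanoic acid (DCC, DMAP, CH2Cl2) to the bis(phosphonopropanoate) F4. A Still–Gennari olefination of F4 with acetaldehyde (KN(SiMe3)2, 18-crown-6, THF, −78 °C) should build both Z-2-methylbut-2-enoates on the molecule and return to the route at 28.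

**Further compounds**

F1 | step 14 | 5-(phenylselanyl) derivative of 22 (7-O-acetyl-1-methylidene-5-(phenylselanyl)longipinan-14,9-olide) | CC(=O)O[C@@H]1C[C@@H](O4)[C@]2(C)[C@@H]3[C@@]([Se]c5ccccc5)([C@H]2C(=C)C[C@H]3C)[C@@]1(C)C4=O
F2 | step 12 | pyrrolidine amide of acid 17 | CC(=O)O[C@@H]1C[C@@H](OC(=O)C1(C)[Se]c1ccccc1)/C(C)=C/[C@H](C)C/C(C)=C/C(=O)N1CCCC1
F3 | step 12 | cyclobutaniminium triflate (pyrrolidinium analogue of ketone 20) | CC(=O)O[C@@H]1C[C@@H](OC(=O)C1(C)[Se]c1ccccc1)[C@]2(C)[C@@H]3C(=[N+]4CCCC4)[C@H]2C(=C)C[C@H]3C.[O-]S(=O)(=O)C(F)(F)F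
F4 | step 18 | 7,9-bis-O-{2-[bis(2,2,2-trifluoroethoxy)phosphoryl]propanoyl} derivative of 25 | CC(C(=O)O[C@@H]1C[C@@H](OC(=O)C(C)P(=O)(OCC(F)(F)F)OCC(F)(F)F)[C@]2(C)[C@@H]3[C@@H]([C@H]2C(=O)C[C@H]3C)[C@@]1(C)CO[Si](C)(C)C(C)(C)C)P(=O)(OCC(F)(F)F)OCC(F)(F)F
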